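The constants used here come from no measurement, and the outcome is calculated.

Take these flasks and follow J.L to its two exits, closing to Q or being caught by J.

    J + L → J.L (k1 = 447 M⁻¹ s⁻¹)
    J.L ⇌ Q (K2 = 12.5, k2 = 0.0435 s⁻¹)
    J + J.L → J.J.L (k3 = 223 M⁻¹ s⁻¹)
    Q ⇌ E (K4 = 1.20, k4 = 0.0143 s⁻¹)
    G ⇌ Q, rate k5*(cs5 - [Q]) while solid is left; crystals form when [Q] > cs5 (cs5 = 0.017 mM, k5 = 0.604 s⁻¹)

common to all: time 2.0 min

| flask | J | L | remark |
|---|---|---|---|
| eta | 0.20 mM | 0.300 mM (fed, over 25 s) | all else is in the flask from the start; the feed brings no volume worth counting |
| delta | 0.20 mM | 0.300 mM (fed, over 1.5 min) | all else is in the flask from the start; the feed brings no volume worth counting |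
| zeta | 0.20 mM | 0.300 mM | everything together at the start |
| alpha | 0.20 mM (fed, over 1.5 min) | 0.300 mM | all else is in the flask from the start; the feed brings no volume worth counting |

- in percentages every species weighs as the J in it: one J.J.L counts as two
- for Q the G are counted in
- as a solid, counted per litre of solution: G
- run time (eta): 2.0 min

1. the flask with the highest amount of J.J.L, in percent of the J charged ("all alike" if they lie within 1.5 percentage points) (eta / delta / zeta / alpha / all alike)
2. final J.J.L, as a percentage of the J charged, in eta
3. final J.J.L, as a percentage of the J charged, in delta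
4. final J.J.L, as a percentage of the J charged, in zeta
5. final J.J.L, as a percentage of the J charged, in alpha

1. I freeze [J] first. J.L closes at 0.0435 s⁻¹ and is caught at 223 M⁻¹ s⁻¹ times [J], so the two exits match at the crossover concentration C = 0.195 mM, which is close to the J charge of 0.20 mM. At frozen [J], the share of J.L caught (a selectivity) is [J]/([J] + C).

2. Each catch takes a second J, so the share of passing J that ends in J.J.L is Y = 2[J]/(2[J] + C).

3. In alpha, the dosing time is 12 lifetimes of J against the charged L, long enough for [J] to hold steady. With [L] frozen too, J is used up pseudo-first-order, and feed balances loss at [J] = 0.0166 mM. So Y = 14.5 %.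

4. In delta, the dosing time is 8.0 lifetimes of L against the charged J, long enough for L to be used about as it arrives early in the feed. [J] therefore slides from 0.20 mM towards zero, and integrating Y along that slide gives 45.6 %.

5. In zeta, J has a half-life of 0.086 min by step 1 alone, shorter than the 0.27 min of J.L by forward closing alone, so J.L piles up and [J] does not hold still. Integrating the catch while J dies away, with closing set aside, gives about 33.3 %. Eta doses over 2.24 lifetimes of L, fewer than the 8.0 of delta, so I place it between zeta and delta.

6. The weak link is the frozen [L] in alpha. Taking the mean [L] as 0.200 mM raises [J] to 0.0249 mM and Y to 20.3 %. I commit to alpha between 14.5 % and 20.3 %, and to delta as the highest.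

The forecast names delta, with 27.5 %, 34 %, 27 % and 16 % for eta, delta, zeta and alpha, holding that “a slow L feed into excess J (delta) favours it most”, and its delta is lower than my slide.

The simulation puts delta highest: eta 29.4 %, delta 37.2 %, zeta 25.3 %, alpha 15.0 %.

Delta stands 8.4 percentage points below my slide and zeta 8 points below my figure. Alpha reads 15.0 %, near the frozen end of my span, although L is down to 46.7 % of its charge at 1.50 min. Now I take the neighbour of alpha charged with 0.12 mM of J, with C and [L] frozen as before. Feed balances loss at [J] = 0.00994 mM, so Y = 9.25 %. That neighbour ends with 8.51 % of its J charge as J.J.L.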